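**Plan**
Retrosynthesis: the pyranone ring is cut at three bonds at once (C4a–C4, C8a–C1, O2–C3), leaving a benzyl-protected aryne, a terminal alkyne and CO2; the aryne precursor is cut at the diaryl ether C–O bond (SNAr on a fluoronitroarene), and the hindered phenoxy-ring phenol is traced to olivetol through a Dakin-type oxidation.
Enabling feature: lactone carbons C1 and C4 sit on the adjacent benzo carbons C8a and C4a, and the aryloxy-bearing C8 is the direct neighbour of C8a; a 3-oxygenated aryne gives exactly this pattern when a carbon nucleophile enters at the remote terminus and CO2 at the terminus next to oxygen.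
Forward: olivetol is formylated, methylated, benzylated and oxidised to the phenol (steps 1–4); this is joined to benzylated 3,5-difluoro-4-nitrophenol, the second fluoride becomes a 4-methoxybenzyl ether and nitro becomes iodide (steps 5–9); unmasking the phenol, then a one-pot retro-Brook shift and triflation, gives the o-silylaryl triflate (steps 10–11).
Rings: both benzene rings are bought; the only ring made is the pyranone, closed in step 12; step 13 removes the two benzyl ethers.
Stereochemistry: the target has no stereocentre and no stereogenic double bond, so nothing has to be controlled.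

Key step: step 12

Remark: isocoumarin numbering (C1 carbonyl, O2, C3, C4, C4a, C5–C8, C8a) is used for the corresponding carbons of the aryne and its precursor; the second oxygen of the central ring is carried as a 4-methoxybenzyl ether because a free ortho-hydroxyl would complicate the diazonium chemistry; all starting materials are taken as commercial.

**Route**

Step 1
Reactants: 1 olivetol (5-pentylbenzene-1,3-diol)
Product: 3 2,4-dihydroxy-6-pentylbenzaldehyde, via iminium chloride 2 (not isolated)
Conditions: POCl3, DMF, 0 °C to rt; then H2O, 50 °C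
Reagents that add atoms: N,N-dimethylformamide CN(C)C=O; water O; phosphoryl chloride O=P(Cl)(Cl)Cl (chloride of 2 only)
Why: Vilsmeier–Haack formylation attacks the resorcinol carbon ortho to one hydroxyl and para to the other, a site that for 5-alkylresorcinols is expected to win over the crowded carbon between the two hydroxyls, and hydrolysis of iminium 2 gives the aldehyde.

Step 2
Reactants: 3 2,4-dihydroxy-6-pentylbenzaldehyde
Product: 4 2-hydroxy-4-methoxy-6-pentylbenzaldehyde
Conditions: MeI (1.05 equiv), K2CO3 (1.0 equiv), acetone, rt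
Reagents that add atoms: iodomethane CI
Why: Williamson etherification with one equivalent of base should alkylate only the 4-hydroxyl, the more acidic one para to the formyl group, because the 2-hydroxyl is held in a hydrogen bond to the aldehyde.

Step 3
Reactants: 4 2-hydroxy-4-methoxy-6-pentylbenzaldehyde
Product: 5 2-(benzyloxy)-4-methoxy-6-pentylbenzaldehyde
Conditions: BnBr, K2CO3, DMF, 60 °C
Reagents that add atoms: benzyl bromide BrCc1ccccc1
Why: Williamson etherification under more forcing conditions overcomes the hydrogen bond and benzylates the remaining chelated hydroxyl.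

Step 4
Reactants: 5 2-(benzyloxy)-4-methoxy-6-pentylbenzaldehyde
Product: 7 2-(benzyloxy)-4-methoxy-6-pentylphenol, via aryl formate 6 (not isolated)
Conditions: mCPBA, CH2Cl2, 0 °C to rt; then K2CO3 (cat.), MeOH, rt
Reagents that add atoms: 3-chloroperoxybenzoic acid O=C(OO)c1cccc(Cl)c1
Why: Baeyer–Villiger oxidation in its Dakin-type variant, in which the electron-rich aryl group with ortho and para alkoxy donors migrates in preference to hydrogen to give formate 6, which mild methanolysis converts into the phenol.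

Step 5
Reactants: 8 3,5-difluoro-4-nitrophenol
Product: 9 5-(benzyloxy)-1,3-difluoro-2-nitrobenzene
Conditions: BnBr, K2CO3, DMF, rt
Reagents that add atoms: benzyl bromide BrCc1ccccc1
Why: Williamson etherification of an acidic nitrophenol, fast enough at room temperature that the weakly nucleophilic phenoxide should not displace fluoride from a second molecule.

Step 6
Reactants: 7 2-(benzyloxy)-4-methoxy-6-pentylphenol; 9 5-(benzyloxy)-1,3-difluoro-2-nitrobenzene (1.2 equiv)
Product: 10 5-(benzyloxy)-1-[2-(benzyloxy)-4-methoxy-6-pentylphenoxy]-3-fluoro-2-nitrobenzene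
Conditions: Cs2CO3, DMF, rt to 40 °C
Reagents that add atoms: none
Why: Nucleophilic aromatic substitution through a Meisenheimer complex at a fluoride ortho to nitro tolerates the doubly ortho-substituted phenoxide, and the first aryloxy group deactivates the ring enough that the second fluoride should stay.

Step 7
Reactants: 10 5-(benzyloxy)-1-[2-(benzyloxy)-4-methoxy-6-pentylphenoxy]-3-fluoro-2-nitrobenzene
Product: 11 5-(benzyloxy)-1-[2-(benzyloxy)-4-methoxy-6-pentylphenoxy]-3-[(4-methoxybenzyl)oxy]-2-nitrobenzene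
Conditions: 4-methoxybenzyl alcohol, NaH, THF, 0 °C to rt
Reagents that add atoms: 4-methoxybenzyl alcohol COc1ccc(CO)cc1
Why: Second nucleophilic aromatic substitution, in which the small alkoxide displaces the remaining nitro-activated fluoride, a far better leaving group in this mechanism than the hindered aryloxide or the benzyloxide para to nitro.

Step 8
Reactants: 11 5-(benzyloxy)-1-[2-(benzyloxy)-4-methoxy-6-pentylphenoxy]-3-[(4-methoxybenzyl)oxy]-2-nitrobenzene
Product: 12 4-(benzyloxy)-2-[2-(benzyloxy)-4-methoxy-6-pentylphenoxy]-6-[(4-methoxybenzyl)oxy]aniline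
Conditions: H2 (1 atm), 5% Pt/C (sulfided), EtOAc, rt
Reagents that add atoms: none
Why: Catalytic hydrogenation over sulfided platinum reduces nitro to amine and, unlike palladium, is expected to leave benzyl and 4-methoxybenzyl ethers untouched.

Step 9
Reactants: 12 4-(benzyloxy)-2-[2-(benzyloxy)-4-methoxy-6-pentylphenoxy]-6-[(4-methoxybenzyl)oxy]aniline
Product: 14 5-(benzyloxy)-1-[2-(benzyloxy)-4-methoxy-6-pentylphenoxy]-2-iodo-3-[(4-methoxybenzyl)oxy]benzene, via diazonium tosylate 13 (not isolated)
Conditions: NaNO2, p-TsOH·H2O, KI, MeCN/H2O, 10 °C to rt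
Reagents that add atoms: potassium iodide [K+].[I-]; sodium nitrite O=N[O-].[Na+] and p-toluenesulfonic acid Cc1ccc(S(=O)(=O)O)cc1 (atoms in 13 only)
Why: Diazotisation followed by copper-free iodo-dediazoniation (a Sandmeyer-type reaction) in a one-pot sulfonic acid protocol suits electron-rich hindered anilines, and cyclisation of the aryl radical onto the phenoxy ring is blocked because both ortho positions of that ring are substituted.

Step 10
Reactants: 14 5-(benzyloxy)-1-[2-(benzyloxy)-4-methoxy-6-pentylphenoxy]-2-iodo-3-[(4-methoxybenzyl)oxy]benzene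
Product: 15 5-(benzyloxy)-3-[2-(benzyloxy)-4-methoxy-6-pentylphenoxy]-2-iodophenol
Conditions: TFA (10% v/v), anisole, CH2Cl2, 0 °C
Reagents that add atoms: none
Why: Acidolysis of the 4-methoxybenzyl ether proceeds through its stabilised benzylic cation, trapped by anisole in a Friedel–Crafts alkylation, at a temperature at which plain benzyl ethers are stable.

Step 11
Reactants: 15 5-(benzyloxy)-3-[2-(benzyloxy)-4-methoxy-6-pentylphenoxy]-2-iodophenol
Product: 18 5-(benzyloxy)-3-[2-(benzyloxy)-4-methoxy-6-pentylphenoxy]-2-(trimethylsilyl)phenyl trifluoromethanesulfonate, via trimethylsilyl ether 16 (not isolated), via lithium 2-silylphenoxide 17 (not isolated)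
Conditions: HMDS, THF, 65 °C, then evaporate; n-BuLi, THF, −78 °C; Tf2O, −78 °C to rt
Reagents that add atoms: hexamethyldisilazane C[Si](C)(C)N[Si](C)(C)C; trifluoromethanesulfonic anhydride O=S(=O)(OS(=O)(=O)C(F)(F)F)C(F)(F)F; n-butyllithium [Li]CCCC (lithium of 17 only)
Why: O-Silylation, iodine–lithium exchange and the anionic 1,3 O-to-C silyl shift (retro-Brook rearrangement) place silicon on the carbon between the two oxygens, and the lithium phenoxide so formed is triflated in the same flask, the standard way from o-halophenols to o-silylaryl triflates.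

Step 12
Reactants: 18 5-(benzyloxy)-3-[2-(benzyloxy)-4-methoxy-6-pentylphenoxy]-2-(trimethylsilyl)phenyl trifluoromethanesulfonate; 19 hept-1-yne (2 equiv); 20 carbon dioxide
Product: 22 6-(benzyloxy)-8-[2-(benzyloxy)-4-methoxy-6-pentylphenoxy]-3-pentyl-1H-isochromen-1-one, via aryne 21 (not isolated)
Conditions: chloro[1,3-bis(2,6-diisopropylphenyl)imidazol-2-ylidene]copper (10 mol %), CsF, Cs2CO3, CO2 (1 atm), MeCN, 100 °C, sealed vessel
Reagents that add atoms: none
Why: Fluoride removes the silyl group of 18 and triflate departs, so aryne 21 is fed in slowly; the monovalent copper acetylide formed from 19 and Cs2CO3 adds across the strained triple bond, the resulting arylcopper inserts CO2, and the copper carboxylate attacks the neighbouring alkyne to give a vinylcopper that is protonated by fresh alkyne, which restarts the cycle. The closest known reaction is the copper–carbene-catalysed three-component coupling of arynes from o-silylaryl triflates with terminal alkynes and CO2 to 3-substituted isocoumarins, applied here to a 3,5-dioxygenated aryne. The pyranone ring closes by 6-endo-dig attack of the carboxylate oxygen on the alkyne carbon bearing the pentyl chain, forming O2–C3 after C4a–C4 and C8a–C1. No stereocentre is formed. The step needs the acetylide carbon to bond to C4a and copper to C8a; the aryloxy group at C8 should secure this, because its inductive pull makes C4a the more electrophilic terminus and stabilises the carbon–copper bond developing next to oxygen (the bias known from 3,5-dimethoxybenzyne), and the bulky diaryl ether also shields C8a. The benzyloxy group at C6, para to C8a, exerts only a weak opposing effect.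

Step 13
Reactants: 22 6-(benzyloxy)-8-[2-(benzyloxy)-4-methoxy-6-pentylphenoxy]-3-pentyl-1H-isochromen-1-one
Product: 23 6-hydroxy-8-(2-hydroxy-4-methoxy-6-pentylphenoxy)-3-pentyl-1H-isochromen-1-one (CNP0409817.0)
Conditions: BCl3, pentamethylbenzene, CH2Cl2, −78 °C; then MeOH/H2O
Reagents that add atoms: none
Why: Lewis acid cleavage of aryl benzyl ethers with BCl3, with pentamethylbenzene as a non-basic scavenger (Friedel–Crafts trapping of the benzyl cation), should at −78 °C spare the aryl methyl ether, the diaryl ether and the lactone.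

**Compound list**
1 | olivetol (5-pentylbenzene-1,3-diol) | CCCCCc1cc(O)cc(O)c1 | starting material
2 | N-[(2,4-dihydroxy-6-pentylphenyl)methylidene]-N-methylmethanaminium chloride | CCCCCc1cc(O)cc(O)c1C=[N+](C)C.[Cl-] | intermediate
3 | 2,4-dihydroxy-6-pentylbenzaldehyde | CCCCCc1cc(O)cc(O)c1C=O | intermediate
4 | 2-hydroxy-4-methoxy-6-pentylbenzaldehyde | CCCCCc1cc(OC)cc(O)c1C=O | intermediate
5 | 2-(benzyloxy)-4-methoxy-6-pentylbenzaldehyde | CCCCCc1cc(OC)cc(OCc2ccccc2)c1C=O | intermediate
6 | 2-(benzyloxy)-4-methoxy-6-pentylphenyl formate | CCCCCc1cc(OC)cc(OCc2ccccc2)c1OC=O | intermediate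
7 | 2-(benzyloxy)-4-methoxy-6-pentylphenol | CCCCCc1cc(OC)cc(OCc2ccccc2)c1O | intermediate
8 | 3,5-difluoro-4-nitrophenol | Oc1cc(F)c([N+](=O)[O-])c(F)c1 | starting material
9 | 5-(benzyloxy)-1,3-difluoro-2-nitrobenzene | O=[N+]([O-])c1c(F)cc(OCc2ccccc2)cc1F | intermediate
10 | 5-(benzyloxy)-1-[2-(benzyloxy)-4-methoxy-6-pentylphenoxy]-3-fluoro-2-nitrobenzene | CCCCCc1cc(OC)cc(OCc2ccccc2)c1Oc1cc(OCc2ccccc2)cc(F)c1[N+](=O)[O-] | intermediate
11 | 5-(benzyloxy)-1-[2-(benzyloxy)-4-methoxy-6-pentylphenoxy]-3-[(4-methoxybenzyl)oxy]-2-nitrobenzene | CCCCCc1cc(OC)cc(OCc2ccccc2)c1Oc1cc(OCc2ccccc2)cc(OCc2ccc(OC)cc2)c1[N+](=O)[O-] | intermediate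
12 | 4-(benzyloxy)-2-[2-(benzyloxy)-4-methoxy-6-pentylphenoxy]-6-[(4-methoxybenzyl)oxy]aniline | CCCCCc1cc(OC)cc(OCc2ccccc2)c1Oc1cc(OCc2ccccc2)cc(OCc2ccc(OC)cc2)c1N | intermediate
13 | 4-(benzyloxy)-2-[2-(benzyloxy)-4-methoxy-6-pentylphenoxy]-6-[(4-methoxybenzyl)oxy]benzenediazonium p-toluenesulfonate | CCCCCc1cc(OC)cc(OCc2ccccc2)c1Oc1cc(OCc2ccccc2)cc(OCc2ccc(OC)cc2)c1[N+]#N.Cc1ccc(S(=O)(=O)[O-])cc1 | intermediate
14 | 5-(benzyloxy)-1-[2-(benzyloxy)-4-methoxy-6-pentylphenoxy]-2-iodo-3-[(4-methoxybenzyl)oxy]benzene | CCCCCc1cc(OC)cc(OCc2ccccc2)c1Oc1cc(OCc2ccccc2)cc(OCc2ccc(OC)cc2)c1I | intermediate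
15 | 5-(benzyloxy)-3-[2-(benzyloxy)-4-methoxy-6-pentylphenoxy]-2-iodophenol | CCCCCc1cc(OC)cc(OCc2ccccc2)c1Oc1cc(OCc2ccccc2)cc(O)c1I | intermediate
16 | {5-(benzyloxy)-3-[2-(benzyloxy)-4-methoxy-6-pentylphenoxy]-2-iodophenoxy}trimethylsilane | CCCCCc1cc(OC)cc(OCc2ccccc2)c1Oc1cc(OCc2ccccc2)cc(O[Si](C)(C)C)c1I | intermediate
17 | lithium 5-(benzyloxy)-3-[2-(benzyloxy)-4-methoxy-6-pentylphenoxy]-2-(trimethylsilyl)phenoxide | CCCCCc1cc(OC)cc(OCc2ccccc2)c1Oc1cc(OCc2ccccc2)cc([O-])c1[Si](C)(C)C.[Li+] | intermediate
18 | 5-(benzyloxy)-3-[2-(benzyloxy)-4-methoxy-6-pentylphenoxy]-2-(trimethylsilyl)phenyl trifluoromethanesulfonate | CCCCCc1cc(OC)cc(OCc2ccccc2)c1Oc1cc(OCc2ccccc2)cc(OS(=O)(=O)C(F)(F)F)c1[Si](C)(C)C | intermediate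
19 | hept-1-yne | CCCCCC#C | starting material
20 | carbon dioxide | O=C=O | starting material
21 | 5-(benzyloxy)-3-[2-(benzyloxy)-4-methoxy-6-pentylphenoxy]benzyne (triple bond between the former C–Si and C–OTf carbons, C8a and C4a) | CCCCCc1cc(OC)cc(OCc2ccccc2)c1OC1=CC(OCc2ccccc2)=CC#C1 | intermediate
22 | 6-(benzyloxy)-8-[2-(benzyloxy)-4-methoxy-6-pentylphenoxy]-3-pentyl-1H-isochromen-1-one | CCCCCc1cc2cc(OCc3ccccc3)cc(Oc3c(OCc4ccccc4)cc(OC)cc3CCCCC)c2c(=O)o1 | intermediate
23 | 6-hydroxy-8-(2-hydroxy-4-methoxy-6-pentylphenoxy)-3-pentyl-1H-isochromen-1-one | CCCCCc1cc2cc(O)cc(Oc3c(O)cc(OC)cc3CCCCC)c2c(=O)o1 | target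

**Count and risks**
Total step count: 13. Longest linear sequence: 12 steps (steps 1–4 and 6–13, from olivetol).

Steps most likely to fail:

1. Step 12. The copper acetylide may be carboxylated directly by CO2, or the aryne may be consumed by hydroalkynylation or oligomerisation before CO2 is taken up, and some acetylide may add at C8a. The fallback builds the lactone stepwise and sets out from 14.
 - Iodine–lithium exchange (n-BuLi, THF, −78 °C) and quenching with methyl chloroformate would give methyl 4-(benzyloxy)-2-[2-(benzyloxy)-4-methoxy-6-pentylphenoxy]-6-[(4-methoxybenzyl)oxy]benzoate F1.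
 - TFA/anisole would free methyl 4-(benzyloxy)-2-[2-(benzyloxy)-4-methoxy-6-pentylphenoxy]-6-hydroxybenzoate F2.
 - Tf2O/pyridine would give methyl 4-(benzyloxy)-2-[2-(benzyloxy)-4-methoxy-6-pentylphenoxy]-6-{[(trifluoromethyl)sulfonyl]oxy}benzoate F3.
 - Sonogashira coupling with 19 (PdCl2(PPh3)2, CuI, Et3N, DMF, 70 °C) would give methyl 4-(benzyloxy)-2-[2-(benzyloxy)-4-methoxy-6-pentylphenoxy]-6-(hept-1-yn-1-yl)benzoate F4.
 - Acid-promoted 6-endo-dig lactonisation with loss of the ester methyl group (AgOTf, p-TsOH, ClCH2CH2Cl, 60 °C) would come back to the route at 22.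

2. Step 9. The diazonium ion may be reduced to the arene or hydrolysed instead of taking up iodide, and the acidic medium may erode the 4-methoxybenzyl ether. The fallback separates diazotisation from carbon–iodine bond formation and sets out from 12.
 - Brief diazotisation at 0 °C (NaNO2, HCl, THF/H2O) and immediate quenching into pyrrolidine/K2CO3 would give the isolable triazene 1-({4-(benzyloxy)-2-[2-(benzyloxy)-4-methoxy-6-pentylphenoxy]-6-[(4-methoxybenzyl)oxy]phenyl}diazenyl)pyrrolidine F5.
 - Heating F5 in iodomethane (sealed tube, 110 °C) would deliver the aryl iodide under anhydrous, non-reducing conditions and come back to the route at 14.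

3. Step 11. Attack of n-BuLi at silicon or protonation of the aryllithium may outrun the O-to-C silyl shift at this congested carbon, giving desilylated or deiodinated phenol. The fallback installs silicon intermolecularly before the oxygen is unmasked and sets out from 14.
 - Iodine–lithium exchange (n-BuLi, THF, −78 °C) and trapping with Me3SiCl would give {4-(benzyloxy)-2-[2-(benzyloxy)-4-methoxy-6-pentylphenoxy]-6-[(4-methoxybenzyl)oxy]phenyl}trimethylsilane F6.
 - Oxidative removal of the 4-methoxybenzyl group with DDQ (CH2Cl2/pH 7 buffer), chosen to avoid acid-induced protodesilylation, would give 5-(benzyloxy)-3-[2-(benzyloxy)-4-methoxy-6-pentylphenoxy]-2-(trimethylsilyl)phenol F7.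
 - Tf2O/pyridine (CH2Cl2, 0 °C) would come back to the route at 18.

Further compounds
F1 | step 12 | methyl 4-(benzyloxy)-2-[2-(benzyloxy)-4-methoxy-6-pentylphenoxy]-6-[(4-methoxybenzyl)oxy]benzoate | CCCCCc1cc(OC)cc(OCc2ccccc2)c1Oc1cc(OCc2ccccc2)cc(OCc2ccc(OC)cc2)c1C(=O)OC
F2 | step 12 | methyl 4-(benzyloxy)-2-[2-(benzyloxy)-4-methoxy-6-pentylphenoxy]-6-hydroxybenzoate | CCCCCc1cc(OC)cc(OCc2ccccc2)c1Oc1cc(OCc2ccccc2)cc(O)c1C(=O)OC
F3 | step 12 | methyl 4-(benzyloxy)-2-[2-(benzyloxy)-4-methoxy-6-pentylphenoxy]-6-{[(trifluoromethyl)sulfonyl]oxy}benzoate | CCCCCc1cc(OC)cc(OCc2ccccc2)c1Oc1cc(OCc2ccccc2)cc(OS(=O)(=O)C(F)(F)F)c1C(=O)OC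
F4 | step 12 | methyl 4-(benzyloxy)-2-[2-(benzyloxy)-4-methoxy-6-pentylphenoxy]-6-(hept-1-yn-1-yl)benzoate | CCCCCC#Cc1cc(OCc2ccccc2)cc(Oc2c(OCc3ccccc3)cc(OC)cc2CCCCC)c1C(=O)OC
F5 | step 9 | 1-({4-(benzyloxy)-2-[2-(benzyloxy)-4-methoxy-6-pentylphenoxy]-6-[(4-methoxybenzyl)oxy]phenyl}diazenyl)pyrrolidine | CCCCCc1cc(OC)cc(OCc2ccccc2)c1Oc1cc(OCc2ccccc2)cc(OCc2ccc(OC)cc2)c1N=NN1CCCC1
F6 | step 11 | {4-(benzyloxy)-2-[2-(benzyloxy)-4-methoxy-6-pentylphenoxy]-6-[(4-methoxybenzyl)oxy]phenyl}trimethylsilane | CCCCCc1cc(OC)cc(OCc2ccccc2)c1Oc1cc(OCc2ccccc2)cc(OCc2ccc(OC)cc2)c1[Si](C)(C)C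
F7 | step 11 | 5-(benzyloxy)-3-[2-(benzyloxy)-4-methoxy-6-pentylphenoxy]-2-(trimethylsilyl)phenol | CCCCCc1cc(OC)cc(OCc2ccccc2)c1Oc1cc(OCc2ccccc2)cc(O)c1[Si](C)(C)C
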